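**Assumption:** the target SMILES has no stereocentres and no stereogenic double bonds, so Mururin C is achiral and "single enantiomer" does not apply. The route has not been run; it rests on known reaction types applied to new substrates.

## Retrosynthetic overview

1. The obvious route (Sonogashira/heteroannulation to the 2-arylbenzofuran, then Vilsmeier formylation) is avoided.
2. The furan ring and the C3-CHO are unmasked together from an acyclic 2-aryl-3,3-dimethoxy-propiophenone: the phenol O adds to the ketone carbon and the acetal becomes the aldehyde.
3. Key step: that keto-acetal comes from a 2-alkoxychalcone by iodine(III)-mediated oxidative 1,2-aryl shift, which makes the future C3–C3a bond by migration.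
4. The chalcone comes from a Claisen–Schmidt condensation of a bis-MOM 3,4-dihydroxy-5-methoxyacetophenone (from acetosyringone) with a MOM-protected 5-(3-hydroxypropyl)-o-vanillin (from dihydroconiferyl alcohol).
5. Ring order: both benzene rings are purchased; the furan is the only ring formed, in the last step, together with global deprotection.

## Route

**Step 1**
Reactants: 1, acetosyringone (4'-hydroxy-3',5'-dimethoxyacetophenone)
Product: 2, 1-(3,4-dihydroxy-5-methoxyphenyl)ethanone
Conditions: AlCl3 (1.2 equiv), pyridine (4.5 equiv), CH2Cl2, reflux; then 2 M HCl
Reagents that add atoms: none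
Why: Chelation-directed ortho-demethylation (Lange AlCl3/pyridine method): the aluminium phenoxide activates only a neighbouring OMe for SN2 demethylation by pyridine, and the resulting aluminium catecholate resists a second cleavage.

**Step 2**
Reactants: 2, 1-(3,4-dihydroxy-5-methoxyphenyl)ethanone
Product: 3, 1-[3-methoxy-4,5-bis(methoxymethoxy)phenyl]ethanone
Conditions: MOMCl (3 equiv), i-Pr2NEt (4 equiv), CH2Cl2, 0 °C to rt
Reagents that add atoms: chloromethyl methyl ether, COCCl (two equivalents incorporated)
Why: Standard phenol O-alkylation (MOM acetal formation); the methyl ketone is inert, and MOM is base-stable for the aldol and acid-labile for the final step.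

**Step 3**
Reactants: 4, dihydroconiferyl alcohol (4-(3-hydroxypropyl)-2-methoxyphenol)
Product: 5, 2-hydroxy-5-(3-hydroxypropyl)-3-methoxybenzaldehyde
Conditions: MgCl2 (3 equiv), Et3N (5 equiv), (CH2O)n (7 equiv), MeCN, reflux; then 1 M HCl
Reagents that add atoms: paraformaldehyde (formaldehyde), C=O
Why: Casnati–Skattebøl magnesium-phenoxide ortho-formylation delivers formaldehyde only ortho to the phenol (one free ortho position), with Oppenauer-type oxidation by excess CH2O giving the aldehyde; hemiformals of the side-chain alcohol revert on acidic work-up.

**Step 4**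
Reactants: 5, 2-hydroxy-5-(3-hydroxypropyl)-3-methoxybenzaldehyde
Product: 6, 5-(3-hydroxypropyl)-3-methoxy-2-(methoxymethoxy)benzaldehyde
Conditions: MOMCl (1.15 equiv), K2CO3, acetone, 0 °C to rt
Reagents that add atoms: chloromethyl methyl ether, COCCl
Why: Chemoselective phenoxide O-alkylation: K2CO3 ionises only the acidic salicylaldehyde phenol, so the neutral primary alcohol is left free.

**Step 5**
Reactants: 3, 1-[3-methoxy-4,5-bis(methoxymethoxy)phenyl]ethanone; 6, 5-(3-hydroxypropyl)-3-methoxy-2-(methoxymethoxy)benzaldehyde
Product: 7, (E)-3-[5-(3-hydroxypropyl)-3-methoxy-2-(methoxymethoxy)phenyl]-1-[3-methoxy-4,5-bis(methoxymethoxy)phenyl]prop-2-en-1-one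
Conditions: KOH (4 equiv), EtOH, rt
Reagents that add atoms: none
Why: Claisen–Schmidt aldol condensation of a methyl ketone with a non-enolisable aldehyde gives the E-enone by E1cB dehydration; MOM ethers and the free alcohol are stable to base.

**Step 6 (key step)**
Reactants: 7, the E-chalcone
Product: 8, (±)-2-[5-(3-hydroxypropyl)-3-methoxy-2-(methoxymethoxy)phenyl]-3,3-dimethoxy-1-[3-methoxy-4,5-bis(methoxymethoxy)phenyl]propan-1-one
Conditions: PhI(OH)OTs (1.3 equiv), MeOH, 0 °C to rt, short reaction time; NaHCO3/Na2S2O3 quench
Reagents that add atoms: methanol, CO (two OMe groups)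
Why: Hypervalent-iodine oxidative rearrangement of a chalcone: α-iodination with β-methoxylation, then loss of PhI with 1,2-shift of the electron-rich ortho-alkoxyaryl group through a phenonium ion and MeOH capture gives the β-keto dimethyl acetal; the reaction runs in an alcohol solvent so the remote primary OH is a spectator, and the new stereocentre is racemic and destroyed in step 7.

**Step 7**
Reactants: 8, the keto-acetal
Product: 9, Mururin C, 2-(3,4-dihydroxy-5-methoxyphenyl)-5-(3-hydroxypropyl)-7-methoxybenzofuran-3-carbaldehyde
Conditions: p-TsOH·H2O (4 equiv), (CF3)2CHOH, rt; then H2O work-up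
Reagents that add atoms: water, O (aldehyde oxygen from acetal hydrolysis)
Why: Acid-mediated cascade in which all three phenolic MOM ethers cleave, the freed ortho-phenol adds to the protonated aryl ketone and dehydrates to the aromatic benzofuran, and the acetal hydrolyses to the 3-CHO; strong acid in HFIP is the known condition that funnels the reversibly formed 2-methoxy-dihydrobenzofuran to the 2-aryl-3-formylbenzofuran instead of the 3-aroyl isomer.

## Compound list

1 | acetosyringone | CC(=O)c1cc(OC)c(O)c(OC)c1 | starting material
2 | 1-(3,4-dihydroxy-5-methoxyphenyl)ethanone | CC(=O)c1cc(O)c(O)c(OC)c1 | intermediate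
3 | 1-[3-methoxy-4,5-bis(methoxymethoxy)phenyl]ethanone | CC(=O)c1cc(OC)c(OCOC)c(OCOC)c1 | intermediate
4 | dihydroconiferyl alcohol | COc1cc(CCCO)ccc1O | starting material
5 | 2-hydroxy-5-(3-hydroxypropyl)-3-methoxybenzaldehyde | COc1cc(CCCO)cc(C=O)c1O | intermediate
6 | 5-(3-hydroxypropyl)-3-methoxy-2-(methoxymethoxy)benzaldehyde | COCOc1c(OC)cc(CCCO)cc1C=O | intermediate
7 | (E)-chalcone | COCOc1c(OC)cc(CCCO)cc1/C=C/C(=O)c1cc(OC)c(OCOC)c(OCOC)c1 | intermediate
8 | (±)-rearranged keto dimethyl acetal | COCOc1c(OC)cc(CCCO)cc1C(C(OC)OC)C(=O)c1cc(OC)c(OCOC)c(OCOC)c1 | intermediate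
9 | Mururin C | COc1cc(-c2oc3c(OC)cc(CCCO)cc3c2C=O)cc(O)c1O | target

## Summary

Total steps: 7. Longest linear sequence: 5 (steps 3, 4, 5, 6, 7; the ketone branch, steps 1, 2, 5, 6, 7, is equally long).

Three steps most likely to fail, with fallbacks:

1. **Step 6 (I(III) 1,2-aryl shift).** Risks are α,β-dimethoxylation without migration, premature MOM loss from the TsOH by-product, and over-oxidation of the electron-rich rings. Fallback: switch from aryl shift to acyl shift. Epoxidise chalcone 7 (H2O2/NaOH, Weitz–Scheffer) and treat the epoxide with BF3·OEt2 (House–Meinwald 1,2-acyl migration). This gives the same Ar'CO–CH(Ar)–CHO skeleton as the free β-keto aldehyde, which is cyclised as in step 7.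

2. **Step 7 (deprotection/cyclisation cascade).** Risks are closure onto the acetal carbon to give the 3-aroylbenzofuran isomer, and hydroxymethylation of the catechol ring by released formaldehyde. Fallback: remove the regiochemical question by making the 2-arylbenzofuran without the C3 carbon. Reduce 5 to the salicyl alcohol, convert it to the phosphonium salt, and run an intramolecular Wittig with the acid chloride of protected 3-O-methylgallic acid. Then install the CHO by Vilsmeier–Haack formylation at C3 and deprotect.

3. **Step 3 (Mg-mediated ortho-formylation with a free alcohol and a chelating ortho-OMe).** Risks are sluggish reaction and hemiformal or methoxymethyl by-products. Fallback: change from electrophilic formylation to directed ortho-metalation. Protect 4 as the aryl MOM ether and primary TBS ether, lithiate ortho to OMOM (n-BuLi/TMEDA, THF, 0 °C), and quench with DMF. The TBS analogue of 6 is carried forward and is cleaved by the acid in step 7.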